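**Assumptions**

- Eremophilane numbering is used for all bicyclic compounds (ring A = C1–C5 and C10, ring B = C5–C10, C11–C13 = isopropylidene carbons); β is the face of the decalin that carries the C5 methyl group, α the opposite face.
- (S)-Pent-1-yn-3-ol is treated as a purchasable chiral building block.
- Metal enolates, alkoxides and acetylides formed by deprotonation are regarded as the reacting form of the numbered compound and carry no number of their own.
- Checked atom by atom against the target, 2, 3 and 4 are self-consistent (4 has C5 in the required sense and C4 and C10 in the opposite sense), so their structures are used unchanged. The diene is kept as its tert-butyldimethylsilyl ether because that group survives the strong Lewis acid and afterwards masks the C3 carbonyl while the C9 carbonyl is worked on.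

## Structural features

The target is an eremophilane, a trans-fused decalin. Ring A (C1–C5, C10) carries an equatorial ester oxygen at C3, an equatorial methyl at C4 and the axial angular methyl on the quaternary C5. Ring B (C5–C10) carries the C7=C11 isopropylidene group, the C8 ketone and an equatorial hydroxyl at C9; the ring centres are 3R,4R,5R,9S,10R. The five stereocentres C3, C4, C5, C10 and C9 are contiguous, and the quaternary C5 is flanked on both sides by stereogenic CH groups. The C3 oxygen is acylated by (S,Z)-4-[(Z)-hex-2-enoyloxy]hex-2-enoic acid, a chain with two Z enoates and an allylic acyloxy stereocentre. The fragile groups are these Z enoates (Z to E isomerisation under nucleophilic or basic catalysis; a free 4-hydroxyl in the Z series would close to a butenolide), the α-ketol at C8/C9 and the cross-conjugated enone. The real difficulty is the congested C4–C5–C10 array around the all-carbon quaternary centre, together with telling three oxygenated carbons (C3, C8, C9) apart. The key step uses the fact that C5=C10, with its C5 methyl and a carbonyl at C9, is the olefin of 3-methylcyclohex-2-enone, while C1–C4, with the C3 oxygen and the C4 methyl, is the silyl dienol ether of ethyl vinyl ketone. A [4+2] union across C5=C10 therefore forms C4–C5 and C1–C10 and builds ring A onto a ready-made ring B. Of the three centres so created only C5 is permanent, since C4 and C10 each lie α to a carbonyl (C3 once unmasked, C9) and can be adjusted afterwards.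

## Logic of the disconnections

29 is traced to 28 by cutting the O–Si bond at C9. The α-ketol hydroxyl is kept masked until the C3 ester is in place so that acylation is unambiguous. The demand is a final desilylation mild enough for two Z enoates and an allylic ester.

28 is cut at the acyl–oxygen bond of the C3 ester into 20 and 26. This is the most convergent cut: it removes the whole sensitive chain and leaves a decalin core and a C12 acid that are made independently. The forward step must acylate a hindered secondary alcohol without isomerising the activated Z enoate.

26 is traced to 25 by turning both Z olefins into alkynes, so that one cis semihydrogenation sets both geometries and the 4-oxygen is never free in the Z series. 25 is cut at its internal ester into 22 and 24 (from 23), and 22 at the carboxyl–alkyne bond into 21 and a one-carbon electrophile. The stereocentre is bought; the demand is O-acylation in the presence of a free carboxyl group.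

20 is traced to 19 by restoring the C3 benzyl-type ether. 19 comes from 17 (through 18) by cutting the C7=C11 π bond to a β-hydroxy ketone, and 17 from 15 and 16 by cutting the C7–C11 bond (aldol). Three carbons leave and ring B becomes a plain α-silyloxy ketone. The demands are enolisation toward C7 and a C3 protecting group orthogonal to the C9 silyl ether.

15 is traced to 14 (O–Si), 14 to 12 by returning the C8 carbonyl to a carbinol (through 13), and 12 to 11 by cutting both C–O bonds of the cis-diol back to the C8=C9 olefin. Two oxygens and the C9 stereocentre thus come from an olefin. The demands are attack from the α face (anti to the axial C5 methyl) and oxidation of the axial C8 hydroxyl in preference to the equatorial C9 hydroxyl.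

11 is traced to 10 (ether), 10 to 9 (C3–H bond), and 9 to 7 through 8 (enol ether hydrolysis and inversion of C4). C3 and C4 are thereby reduced to a masked ketone. Because the axial C5 methyl is syn-axial to the trajectory of axial hydride attack at C3, the reduction must be thermodynamically controlled (dissolving metal), not a small-hydride reduction. C4 is set by equilibration to the equatorial methyl.

7 is traced to 6 (C9–H to C9–OTf), 6 to 5 (enol triflate to ketone) and 5 to 4 (inversion of C10). The C9 carbonyl of the cycloadduct is used twice: to invert the ring fusion and then to place the olefin regiospecifically at C8=C9. The inversion is placed on the silyl enol ether stage because the trans preference should be strongest there and the two carbonyl groups stay differentiated.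

4 is cut at C4–C5 and C1–C10 (retro-[4+2]) into 2 and 3. One ring, two skeletal bonds and the quaternary centre are removed in a single operation, and both fragments are commercial or one step away. The forward step needs a catalyst that activates a β,β-disubstituted enone and chooses one of its faces, and it needs the nucleophilic diene terminus to bond to the β-carbon.

2 is traced to 1 by cutting the O–Si bond. The demand is the Z enol ether geometry.

## Other disconnections considered

Alternative 1: The cut is through C7–C8 and O–C11 of the decalin-fused isoxazoline A1 (retro-dipolar cycloaddition). It leads to the monocyclic nitro compound A2, a cyclohexane with methyl and prenyl on C5 and a 2-nitro-1-silyloxyethyl chain on C10. In the forward step PhNCO and Et3N dehydrate the nitro group to a nitrile oxide, which adds across C7=C11 and closes ring B together with the heterocycle. N–O hydrogenolysis of A1 (Raney Ni, H2, B(OH)3) would give one C7 epimer of 17, and dehydration would give 19. In its favour, one step delivers ring B with the masked C8 carbonyl, the C9 oxygen and the C11 oxygen, so the enol triflate, olefin, diol, selective oxidation and aldol stages are not needed; on functional-group economy in ring B this alternative is better than the chosen plan. The C7 centre is of no consequence, and the tether fixes the regiochemistry as reliably as polarity does in the chosen step (equal). Against it, the cycloaddition creates no permanent stereocentre. C3, C4, the quaternary C5, C10 and C9 would all have to be set beforehand on a flexible monocycle in A2, which is the hard part of the problem left unsolved. A trisubstituted olefin is a slow dipolarophile, so dimerisation of the nitrile oxide competes. The silyloxy group at C9 is β to the nitro carbon and can be eliminated by the amine. After ring closure the alternative needs about two steps to reach 19 against eleven in the chosen route, but the way to A2 should cost more than it saves.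

Alternative 2: The cut is through C5–C10 and C1–C2 of the octalone A3 (retro-intramolecular Diels–Alder), giving the acyclic silyloxytrienone A4. On heating, the diene C2=C3(OSi)–C4=C5 would add to the vinyl ketone C10=C1 and close both rings at once. In its favour, both rings and the quaternary centre arise together with the entropic help of a tether, which is better than an intermolecular union with a weak dienophile. The C8 oxygen is already present, so ring B needs only a redox exchange between C8 and C9 to reach 15, without triflate, dihydroxylation or selective diol oxidation; on this point the alternative is also better. A wrong ring fusion could be corrected at C10 by base, the same remedy as in the chosen plan (equal). Against it, the diene terminus C5 is fully substituted and C4 is substituted as well, so one group must point inside in the s-cis conformer; rates should be low and the temperature needed invites hydrogen shifts and loss of the silyl group. The exo/endo preference that decides the fusion is hard to predict. The absolute configuration rests on the single C8 stereocentre in the tether, which must first be made enantiopure and exerts only moderate control over the diene face, whereas the chosen plan uses catalyst control with achiral, commercial partners. The geometry of the tetrasubstituted C4=C5 bond in A4 has to be secured too. A linear synthesis of A4 of roughly eight to ten steps makes the overall count comparable.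

Alternative 3: The cut is through C5–C6 of the decalone A5, which is identical with 15, giving A6, a methylenecyclohexane whose C10 side chain ends in a vinyl ketone. In the forward step Fe(acac)3 and PhSiH3 would transfer a hydrogen atom to the exocyclic methylene carbon, and the tertiary C5 radical would add to C6 of the enone (6-endo Giese addition), closing ring B. In its favour, radical bond formation tolerates steric congestion at a quaternary carbon better than a cycloaddition to a β,β-disubstituted enone, and the conditions spare both protecting groups; both points are better. It delivers 15 directly, so the last part of the route is shared and the triflate, reduction, dihydroxylation, oxidation and silylation steps are avoided. Against it, C5 and the ring fusion are set under substrate control by the way the chain folds onto the planar radical. Such closures can give cis/trans mixtures, and a wrong C5 cannot be repaired, unlike C10 in the chosen plan. Direct reduction of the enone or of the radical competes. A6 needs four stereocentres (C3, C4, C10, C9) on a monocycle together with a sensitive α-silyloxy vinyl ketone, so the stereochemical burden is moved, not removed. The chosen plan sets C5 by catalyst control in the second step; overall length should be similar or longer for the alternative.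

Key step: step 2

## Route

Step 1
Reactants: 1 ethyl vinyl ketone (pent-1-en-3-one)
Product: 2 (Z)-3-(tert-butyldimethylsilyloxy)penta-1,3-diene
Conditions: TBSOTf, Et3N, CH2Cl2, 0 °C
Reagents that add atoms: tert-butyldimethylsilyl triflate, CC(C)(C)[Si](C)(C)OS(=O)(=O)C(F)(F)F
Why: Soft enolisation of the ethyl ketone by the silyl triflate–amine pair gives the silyl dienol ether, with the Z enol ether (oxygen and methyl cis) favoured as usual for ethyl ketones; silyl enol ether formation; this geometry places the methyl outside in the s-cis diene, which the cycloaddition needs.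

Step 2
Reactants: 3 3-methylcyclohex-2-en-1-one; 2 (Z)-3-(tert-butyldimethylsilyloxy)penta-1,3-diene
Product: 4 cis-fused 3-(tert-butyldimethylsilyloxy)-4α,5β-dimethyl-10βH-octal-2-en-9-one
Conditions: (S)-3,3-diphenyl-1-(2-methylphenyl)tetrahydro-1H,3H-pyrrolo[1,2-c][1,3,2]oxazaborole (20 mol%), HN(SO2CF3)2 (20 mol%), 2 (2.5 equiv), CH2Cl2, −20 °C
Reagents that add atoms: none
Why: The N-protonated oxazaborolidine binds the C9 carbonyl at the lone pair syn to C10 (α-C–H···O contact) and lowers the enone LUMO, and the silyl dienol ether then adds in an asynchronous, Mukaiyama–Michael-like [4+2] cycloaddition in which C4–C5 runs ahead of C1–C10. The closest known reactions are Lewis-acid-promoted Diels–Alder additions of 2-silyloxydienes to 3-substituted cyclohexenones and oxazaborolidinium-catalysed Diels–Alder reactions of cyclic enones. Ring A closes as a six-membered ring by intermolecular [4+2] annulation across C5=C10, leaving the enol ether double bond at C2=C3. C5 is set by the catalyst: in the binding model one phenyl group of the (S)-configured catalyst covers the Re face, so the diene should add to the Si face at C5 and C10, which is the face that gives the 5β-methyl. C10 follows from suprafacial addition to the ring olefin, hence the cis fusion (10β-H). C4 follows from the Z enol ether geometry together with the endo orientation of ring B, which places the C4 methyl anti to the C5 methyl. The step needs regioselectivity (the nucleophilic C4 terminus bonds to the β-carbon C5, secured by the polarity of the partners) and facial selectivity (catalyst); only C5 has to be right, because C4 and C10 are corrected in steps 3 and 6.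

Step 3
Reactants: 4 cis-fused adduct
Product: 5 trans-fused 3-(tert-butyldimethylsilyloxy)-4α,5β-dimethyl-10αH-octal-2-en-9-one
Conditions: DBU, toluene, 90 °C
Reagents that add atoms: none
Why: C10 is α to the C9 carbonyl and inverts by reversible enolisation (thermodynamic epimerisation); the trans isomer should be favoured because its pseudoaxial 4α-methyl, held axial by A(1,2) strain with the C3 silyloxy group, lies anti to the axial C5 methyl, whereas in the cis isomer it is either syn-axial to C9 or pushed against the silyloxy group.

Step 4
Reactants: 5 trans-fused ketone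
Product: 6 trans-fused 3-(tert-butyldimethylsilyloxy)-4α,5β-dimethyl-10αH-octa-2,8-dien-9-yl trifluoromethanesulfonate
Conditions: KN(SiMe3)2, THF, −78 °C; PhNTf2, −78 → 0 °C
Reagents that add atoms: N-phenylbis(trifluoromethanesulfonimide), O=S(=O)(N(c1ccccc1)S(=O)(=O)C(F)(F)F)C(F)(F)F
Why: The hindered amide removes a proton from the C8 methylene and not from the C10 methine next to the quaternary carbon, and O-sulfonylation of the potassium enolate fixes the double bond at C8=C9; kinetic enol triflate formation.

Step 5
Reactants: 6 enol triflate
Product: 7 trans-fused 3-(tert-butyldimethylsilyloxy)-4α,5β-dimethyl-10αH-octa-2,8-diene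
Conditions: Pd(OAc)2 (5 mol%), PPh3 (10 mol%), Bu3N, HCO2H, DMF, 60 °C
Reagents that add atoms: none
Why: Oxidative addition of zerovalent palladium into the C9–OTf bond, formate exchange, loss of CO2 and reductive elimination replace the triflate by hydrogen without moving the olefin; palladium-catalysed formate reduction of an enol triflate, run amine-buffered so that the silyl enol ether survives.

Step 6
Reactants: 7 silyloxy diene
Product: 9 trans-fused 4β,5β-dimethyl-10αH-octal-8-en-3-one (equatorial C4 methyl), via 4α-methyl ketone 8 (not isolated)
Conditions: 1 M HCl, THF, rt; then NaOMe, MeOH, rt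
Reagents that add atoms: none
Why: Acid hydrolysis protonates C2 and frees the C3 ketone with the axial 4α-methyl intact; methoxide then equilibrates C4 through the C3=C4 enolate to the equatorial 4β-methyl, which avoids the syn-axial contacts with H-2 and H-10 (both kinetic axial protonation and thermodynamics point this way), while C10 is no longer acidic; enol ether hydrolysis and epimerisation.

Step 7
Reactants: 9 equatorial-methyl ketone
Product: 10 trans-fused 4β,5β-dimethyl-10αH-octal-8-en-3α-ol (equatorial hydroxyl)
Conditions: Li, NH3 (l), THF, EtOH, −78 °C; NH4Cl
Reagents that add atoms: none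
Why: Dissolving-metal reduction passes through a ketyl and carbanion that is protonated to the more stable equatorial alkoxide, giving 3α-OH; a small hydride would be turned to the α face by the syn-axial C5 methyl and give much axial alcohol; the isolated C8=C9 olefin is inert.

Step 8
Reactants: 10 equatorial alcohol
Product: 11 3α-(4-methoxybenzyloxy)-4β,5β-dimethyl-10αH-octal-8-ene
Conditions: NaH, 4-methoxybenzyl chloride, Bu4NI (cat.), DMF, 0 °C → rt
Reagents that add atoms: 4-methoxybenzyl chloride, COc1ccc(CCl)cc1
Why: Williamson etherification of the sodium alkoxide; the ether is stable to all ring B operations up to step 13 and is later removed oxidatively without touching the silyl ether.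

Step 9
Reactants: 11 olefin
Product: 12 3α-(4-methoxybenzyloxy)-4β,5β-dimethyl-10αH-decalin-8α,9α-diol
Conditions: OsO4 (2 mol%), NMO, acetone/H2O, rt
Reagents that add atoms: N-methylmorpholine N-oxide, C[N+]1([O-])CCOCC1; water, O
Why: Catalytic syn dihydroxylation adds both oxygens from the α face, anti to the axial C5 methyl that stands 1,3 to C9, so the C9 hydroxyl is equatorial as in the target and the C8 hydroxyl is axial.

Step 10
Reactants: 12 cis-diol
Product: 14 9α-hydroxy-3α-(4-methoxybenzyloxy)-4β,5β-dimethyl-10αH-decalin-8-one, via dibutylstannylene acetal 13 (not isolated)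
Conditions: Bu2SnO, toluene, reflux (Dean–Stark); then NBS, CHCl3, rt
Reagents that add atoms: none
Why: The cis-diol forms a five-membered stannylene acetal, and brominolysis of such acetals oxidises the axial hydroxyl of a cis-1,2-diol on a six-membered ring, here the less hindered C8 carbinol, leaving the equatorial C9 hydroxyl; regioselective stannylene-mediated oxidation to an α-ketol.

Step 11
Reactants: 14 α-ketol
Product: 15 9α-(tert-butyldimethylsilyloxy)-3α-(4-methoxybenzyloxy)-4β,5β-dimethyl-10αH-decalin-8-one
Conditions: TBSOTf, 2,6-lutidine, CH2Cl2, −78 → 0 °C
Reagents that add atoms: tert-butyldimethylsilyl triflate, CC(C)(C)[Si](C)(C)OS(=O)(=O)C(F)(F)F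
Why: O-Silylation of the hindered secondary hydroxyl is much faster than enol silylation at low temperature; the bulky silyl ether resists oxygen-to-oxygen migration onto the enolate in step 12.

Step 12
Reactants: 15 silyloxy ketone; 16 acetone
Product: 17 7-(2-hydroxypropan-2-yl)-9α-(tert-butyldimethylsilyloxy)-3α-(4-methoxybenzyloxy)-4β,5β-dimethyl-10αH-decalin-8-one (C7 epimers)
Conditions: LiN(i-Pr)2, THF, −78 °C; ZnCl2; acetone, −78 → −40 °C; aq. NH4Cl
Reagents that add atoms: none
Why: The amide removes a C7 methylene proton rather than the hindered silyloxy-bearing C9 methine, transmetalation to zinc suppresses proton transfer to acetone and retro-aldol, and the enolate adds to acetone; directed aldol addition; the C7 configuration is lost in step 13.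

Step 13
Reactants: 17 aldol
Product: 19 9α-(tert-butyldimethylsilyloxy)-3α-(4-methoxybenzyloxy)eremophil-7(11)-en-8-one, via tertiary mesylate 18 (not isolated)
Conditions: MsCl, Et3N, CH2Cl2, 0 °C; then DBU, rt
Reagents that add atoms: none
Why: Sulfene-mediated mesylation of the tertiary alcohol and E1cB elimination through the C7 enolate give the conjugated tetrasubstituted C7=C11 olefin, not the isopropenyl isomer; aldol dehydration; C9 already has its stable equatorial configuration.

Step 14
Reactants: 19 protected enone
Product: 20 9α-(tert-butyldimethylsilyloxy)-3α-hydroxyeremophil-7(11)-en-8-one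
Conditions: DDQ, CH2Cl2/pH 7 buffer, 0 °C → rt
Reagents that add atoms: none
Why: Single-electron oxidation of the electron-rich benzyl ether and hydrolysis of the oxocarbenium ion free the C3 hydroxyl; oxidative 4-methoxybenzyl ether cleavage, which leaves the silyl ether and the enone alone.

Step 15
Reactants: 21 (S)-pent-1-yn-3-ol
Product: 22 (S)-4-hydroxyhex-2-ynoic acid
Conditions: n-BuLi (2.1 equiv), THF, −78 → 0 °C; CO2, −78 °C → rt; 1 M HCl
Reagents that add atoms: carbon dioxide, O=C=O
Why: The alkoxide–acetylide dianion is carboxylated at carbon, and any carbonate formed at oxygen reverts on acidification; carboxylation of a lithium acetylide; the stereocentre is not touched.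

Step 16
Reactants: 23 hex-2-ynoic acid; 22 (S)-4-hydroxyhex-2-ynoic acid
Product: 25 (S)-4-(hex-2-ynoyloxy)hex-2-ynoic acid, via hex-2-ynoyl chloride 24 (not isolated)
Conditions: (COCl)2, DMF (cat.), CH2Cl2, 0 °C → rt, evaporate; then 22, CH2Cl2, 0 → 40 °C; aqueous work-up
Reagents that add atoms: none
Why: Without base the carboxyl group of 22 is not nucleophilic, so the acid chloride acylates only the hydroxyl, as in the classical O-acylation of hydroxy acids; base is also avoided because alkoxides and amines add to the activated triple bonds.

Step 17
Reactants: 25 diyne acid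
Product: 26 (S,Z)-4-[(Z)-hex-2-enoyloxy]hex-2-enoic acid
Conditions: H2 (1 atm), Pd/CaCO3 poisoned with Pb(OAc)2, quinoline, EtOAc, rt
Reagents that add atoms: none
Why: Syn delivery of hydrogen on the poisoned palladium surface turns both conjugated alkynes into Z olefins and stops there (Lindlar-type semihydrogenation); the 4-oxygen is already acylated, so the Z acid cannot lactonise.

Step 18
Reactants: 26 Z,Z acid; 20 C3 alcohol
Product: 28 9-O-tert-butyldimethylsilyl ether of the target, via mixed trichlorobenzoic anhydride 27 (not isolated)
Conditions: 2,4,6-trichlorobenzoyl chloride, Et3N, toluene, rt; then 20, toluene, 70 °C (no DMAP)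
Reagents that add atoms: none
Why: The alcohol attacks the unhindered enoyl carbonyl of the mixed anhydride (Yamaguchi-type esterification); leaving out the nucleophilic pyridine catalyst removes the conjugate addition–elimination path by which activated Z enoates isomerise, as practised for angelate esters.

Step 19
Reactants: 28 silyl-protected ester
Product: 29 target, 3α-[(S,Z)-4-((Z)-hex-2-enoyloxy)hex-2-enoyloxy]-9α-hydroxyeremophil-7(11)-en-8-one
Conditions: HF·pyridine, pyridine, THF, 0 °C → rt
Reagents that add atoms: none
Why: Buffered fluoride cleaves the Si–O bond under weakly acidic conditions that neither isomerise the Z enoates nor eliminate or migrate the allylic acyloxy group; desilylation.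

## Compound list

1 | ethyl vinyl ketone | CCC(=O)C=C | starting material
2 | (Z)-3-(tert-butyldimethylsilyloxy)penta-1,3-diene | C=C/C(O[Si](C)(C)C(C)(C)C)=C/C | intermediate
3 | 3-methylcyclohex-2-en-1-one | CC1=CC(=O)CCC1 | starting material
4 | cis-fused 3-(tert-butyldimethylsilyloxy)-4α,5β-dimethyl-10βH-octal-2-en-9-one | CC(C)(C)[Si](C)(C)OC1=CC[C@@H]2C(=O)CCC[C@]2(C)[C@@H]1C | intermediate
5 | trans-fused 3-(tert-butyldimethylsilyloxy)-4α,5β-dimethyl-10αH-octal-2-en-9-one | CC(C)(C)[Si](C)(C)OC1=CC[C@H]2C(=O)CCC[C@]2(C)[C@@H]1C | intermediate
6 | trans-fused 3-(tert-butyldimethylsilyloxy)-4α,5β-dimethyl-10αH-octa-2,8-dien-9-yl triflate | CC(C)(C)[Si](C)(C)OC1=CC[C@H]2C(OS(=O)(=O)C(F)(F)F)=CCC[C@]2(C)[C@@H]1C | intermediate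
7 | trans-fused 3-(tert-butyldimethylsilyloxy)-4α,5β-dimethyl-10αH-octa-2,8-diene | CC(C)(C)[Si](C)(C)OC1=CC[C@H]2C=CCC[C@]2(C)[C@@H]1C | intermediate
8 | trans-fused 4α,5β-dimethyl-10αH-octal-8-en-3-one (axial C4 methyl) | O=C1CC[C@H]2C=CCC[C@]2(C)[C@@H]1C | intermediate
9 | trans-fused 4β,5β-dimethyl-10αH-octal-8-en-3-one (equatorial C4 methyl) | O=C1CC[C@H]2C=CCC[C@]2(C)[C@H]1C | intermediate
10 | trans-fused 4β,5β-dimethyl-10αH-octal-8-en-3α-ol | O[C@@H]1CC[C@H]2C=CCC[C@]2(C)[C@H]1C | intermediate
11 | 3α-(4-methoxybenzyloxy)-4β,5β-dimethyl-10αH-octal-8-ene | COc1ccc(CO[C@@H]2CC[C@H]3C=CCC[C@]3(C)[C@H]2C)cc1 | intermediate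
12 | 3α-(4-methoxybenzyloxy)-4β,5β-dimethyl-10αH-decalin-8α,9α-diol | COc1ccc(CO[C@@H]2CC[C@H]3[C@H](O)[C@H](O)CC[C@]3(C)[C@H]2C)cc1 | intermediate
13 | 8α,9α-O-dibutylstannylene acetal of 12 | COc1ccc(CO[C@@H]2CC[C@H]3[C@@H]4O[Sn](CCCC)(CCCC)O[C@@H]4CC[C@]3(C)[C@H]2C)cc1 | intermediate
14 | 9α-hydroxy-3α-(4-methoxybenzyloxy)-4β,5β-dimethyl-10αH-decalin-8-one | COc1ccc(CO[C@@H]2CC[C@H]3[C@H](O)C(=O)CC[C@]3(C)[C@H]2C)cc1 | intermediate
15 | 9α-(tert-butyldimethylsilyloxy)-3α-(4-methoxybenzyloxy)-4β,5β-dimethyl-10αH-decalin-8-one | COc1ccc(CO[C@@H]2CC[C@H]3[C@H](O[Si](C)(C)C(C)(C)C)C(=O)CC[C@]3(C)[C@H]2C)cc1 | intermediate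
16 | acetone | CC(C)=O | starting material
17 | 7-(2-hydroxypropan-2-yl) derivative of 15 (C7 epimers) | COc1ccc(CO[C@@H]2CC[C@H]3[C@H](O[Si](C)(C)C(C)(C)C)C(=O)C(C(C)(C)O)C[C@]3(C)[C@H]2C)cc1 | intermediate
18 | tertiary mesylate of 17 | COc1ccc(CO[C@@H]2CC[C@H]3[C@H](O[Si](C)(C)C(C)(C)C)C(=O)C(C(C)(C)OS(C)(=O)=O)C[C@]3(C)[C@H]2C)cc1 | intermediate
19 | 9α-(tert-butyldimethylsilyloxy)-3α-(4-methoxybenzyloxy)eremophil-7(11)-en-8-one | COc1ccc(CO[C@@H]2CC[C@H]3[C@H](O[Si](C)(C)C(C)(C)C)C(=O)C(=C(C)C)C[C@]3(C)[C@H]2C)cc1 | intermediate
20 | 9α-(tert-butyldimethylsilyloxy)-3α-hydroxyeremophil-7(11)-en-8-one | O[C@@H]1CC[C@H]2[C@H](O[Si](C)(C)C(C)(C)C)C(=O)C(=C(C)C)C[C@]2(C)[C@H]1C | intermediate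
21 | (S)-pent-1-yn-3-ol | CC[C@H](O)C#C | starting material
22 | (S)-4-hydroxyhex-2-ynoic acid | CC[C@H](O)C#CC(=O)O | intermediate
23 | hex-2-ynoic acid | CCCC#CC(=O)O | starting material
24 | hex-2-ynoyl chloride | CCCC#CC(=O)Cl | intermediate
25 | (S)-4-(hex-2-ynoyloxy)hex-2-ynoic acid | CCCC#CC(=O)O[C@H](C#CC(=O)O)CC | intermediate
26 | (S,Z)-4-[(Z)-hex-2-enoyloxy]hex-2-enoic acid | CCC/C=C\C(=O)O[C@H](/C=C\C(=O)O)CC | intermediate
27 | mixed anhydride of 26 with 2,4,6-trichlorobenzoic acid | CCC/C=C\C(=O)O[C@H](/C=C\C(=O)OC(=O)c1c(Cl)cc(Cl)cc1Cl)CC | intermediate
28 | 9-O-tert-butyldimethylsilyl ether of the target | CCC/C=C\C(=O)O[C@H](/C=C\C(=O)O[C@@H]1CC[C@H]2[C@H](O[Si](C)(C)C(C)(C)C)C(=O)C(=C(C)C)C[C@]2(C)[C@H]1C)CC | intermediate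
29 | CNP0170141.1 | CCC/C=C\C(=O)O[C@H](/C=C\C(=O)O[C@@H]1CC[C@H]2[C@H](O)C(=O)C(=C(C)C)C[C@]2(C)[C@H]1C)CC | target

## Step count and least certain steps

Total: 19 steps. Longest linear sequence: 16 steps (steps 1–14, 18, 19); the side chain takes steps 15–17.

Step 2 (key step). The β,β-disubstituted enone may react too slowly with the catalyst-bound pathway, so that protodesilylation or oligomerisation of the diene takes over. Facial discrimination may also be incomplete, because the binding model that predicts the face rests mainly on enones without a β-substituent. The fallback gives up catalyst control and resolves. It sets out from 2 and 3: stoichiometric Me2AlCl in CH2Cl2 at −20 °C should promote the same cycloaddition and give racemic 4, that is 4 together with its mirror image ent-4 F1. Steps 3 to 7 are run on the racemate and carry the mirror-image series ent-5 F2, ent-6 F3, ent-7 F4, ent-8 F5 and ent-9 F6 along to racemic 10, which contains ent-10 F7. Candida antarctica lipase B with vinyl acetate should, by the empirical rule for secondary alcohols, acylate the 3R alcohol and give the acetate of 10 F8, separable from unreacted ent-10 F7. Methanolysis (K2CO3, MeOH) returns 10, where the route is rejoined.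

Step 3. Proton exchange at the hindered C10 methine may be slow, forcing conditions may strip the silyl enol ether, and the equilibrium may be less one-sided than the conformational argument predicts. The fallback replaces thermodynamic by kinetic control and runs from 4 to 5. Thermodynamic silylation (TMSCl, NaI, Et3N, MeCN) should give the C9=C10 trimethylsilyl enol ether of 4 F9. MeLi in THF at −20 °C cleaves only the trimethylsilyl enol ether, and the lithium enolate is protonated at −78 °C with 2,6-di-tert-butyl-4-methylphenol, axially from the α face anti to the C5 methyl, to give 5.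

Step 10. Oxidation may occur at the wrong hydroxyl or go on to cleave the ketol, and the anisyl ring may be brominated. The fallback differentiates the hydroxyls by protection and runs from 12 to 15. Trimethyl orthoacetate with a trace of camphorsulfonic acid gives the cyclic orthoacetate of 12 F10. Mild aqueous acid opens it by the known preference to the axial ester, the 8α-acetate 9α-alcohol F11. Silylation (TBSOTf, 2,6-lutidine) gives the 8α-acetoxy 9α-silyl ether F12. Reductive removal of the acetate (DIBAL-H, −78 °C, chosen to avoid silyl migration) gives the 8α-hydroxy 9α-silyl ether F13, and Dess–Martin oxidation gives 15.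

Step 16. The carboxyl group may be drawn into mixed-anhydride formation and oligoesters, or the HCl set free may add to the activated triple bonds. The fallback protects the acid and runs from 22 to 25. tert-Butyl 2,2,2-trichloroacetimidate without catalyst esterifies only the carboxyl group and gives tert-butyl (S)-4-hydroxyhex-2-ynoate F14. Carbodiimide coupling with 23 (DCC, catalytic DMAP, −20 °C) gives tert-butyl (S)-4-(hex-2-ynoyloxy)hex-2-ynoate F15, and CF3CO2H in CH2Cl2 gives 25.

Step 18. The activated 2-enoyl unit may isomerise from Z to E, and acylation of the hindered C3 hydroxyl may be sluggish without a nucleophilic catalyst. The fallback forms the ester before the olefins exist and runs from 20 and 25 to 28. Coupling (DCC, catalytic DMAP, CH2Cl2, −20 °C) gives the diyne ester of 20 F16, which has no olefin geometry to lose. Semihydrogenation over Pd/CaCO3 poisoned with Pb(OAc)2 in the presence of quinoline then gives 28; the tetrasubstituted enone olefin is not reduced.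

## Further compounds

F1 | step 2 | ent-4 | CC(C)(C)[Si](C)(C)OC1=CC[C@H]2C(=O)CCC[C@@]2(C)[C@H]1C
F2 | step 2 | ent-5 | CC(C)(C)[Si](C)(C)OC1=CC[C@@H]2C(=O)CCC[C@@]2(C)[C@H]1C
F3 | step 2 | ent-6 | CC(C)(C)[Si](C)(C)OC1=CC[C@@H]2C(OS(=O)(=O)C(F)(F)F)=CCC[C@@]2(C)[C@H]1C
F4 | step 2 | ent-7 | CC(C)(C)[Si](C)(C)OC1=CC[C@@H]2C=CCC[C@@]2(C)[C@H]1C
F5 | step 2 | ent-8 | O=C1CC[C@@H]2C=CCC[C@@]2(C)[C@H]1C
F6 | step 2 | ent-9 | O=C1CC[C@@H]2C=CCC[C@@]2(C)[C@@H]1C
F7 | step 2 | ent-10 | O[C@H]1CC[C@@H]2C=CCC[C@@]2(C)[C@@H]1C
F8 | step 2 | acetate of 10 | CC(=O)O[C@@H]1CC[C@H]2C=CCC[C@]2(C)[C@H]1C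
F9 | step 3 | C9=C10 trimethylsilyl enol ether of 4 | CC(C)(C)[Si](C)(C)OC1=CCC2=C(O[Si](C)(C)C)CCC[C@]2(C)[C@@H]1C
F10 | step 10 | cyclic orthoacetate of 12 | COc1ccc(CO[C@@H]2CC[C@H]3[C@@H]4OC(C)(OC)O[C@@H]4CC[C@]3(C)[C@H]2C)cc1
F11 | step 10 | 8α-acetate 9α-alcohol | COc1ccc(CO[C@@H]2CC[C@H]3[C@H](O)[C@H](OC(C)=O)CC[C@]3(C)[C@H]2C)cc1
F12 | step 10 | 8α-acetoxy 9α-silyl ether | COc1ccc(CO[C@@H]2CC[C@H]3[C@H](O[Si](C)(C)C(C)(C)C)[C@H](OC(C)=O)CC[C@]3(C)[C@H]2C)cc1
F13 | step 10 | 8α-hydroxy 9α-silyl ether | COc1ccc(CO[C@@H]2CC[C@H]3[C@H](O[Si](C)(C)C(C)(C)C)[C@H](O)CC[C@]3(C)[C@H]2C)cc1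
F14 | step 16 | tert-butyl (S)-4-hydroxyhex-2-ynoate | CC[C@H](O)C#CC(=O)OC(C)(C)C
F15 | step 16 | tert-butyl (S)-4-(hex-2-ynoyloxy)hex-2-ynoate | CCCC#CC(=O)O[C@H](C#CC(=O)OC(C)(C)C)CC
F16 | step 18 | diyne ester of 20 | CCCC#CC(=O)O[C@H](C#CC(=O)O[C@@H]1CC[C@H]2[C@H](O[Si](C)(C)C(C)(C)C)C(=O)C(=C(C)C)C[C@]2(C)[C@H]1C)CC
A1 | alternative 1 | trans-decalin-fused isoxazoline | COc1ccc(CO[C@@H]2CC[C@H]3[C@H](O[Si](C)(C)C(C)(C)C)C4=NOC(C)(C)[C@@H]4C[C@]3(C)[C@H]2C)cc1
A2 | alternative 1 | nitro prenyl cyclohexane precursor | COc1ccc(CO[C@@H]2CC[C@@H]([C@H](O[Si](C)(C)C(C)(C)C)C[N+](=O)[O-])[C@](C)(CC=C(C)C)[C@H]2C)cc1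
A3 | alternative 2 | trans-fused 3-silyloxy-4,5-dimethyl-8-(4-methoxybenzyloxy)octal-3-en-9-one | CC(C)(C)[Si](C)(C)OC=1CC[C@H]2C(=O)[C@@H](OCc3ccc(OC)cc3)CC[C@]2(C)C=1C
A4 | alternative 2 | acyclic silyloxytrienone | C=CC(=O)[C@@H](OCc1ccc(OC)cc1)CC/C(C)=C(C)/C(O[Si](C)(C)C(C)(C)C)=C
A5 | alternative 3 | trans-decalin-8-one with C9 silyl ether and C3 4-methoxybenzyl ether (identical with 15) | COc1ccc(CO[C@@H]2CC[C@H]3[C@H](O[Si](C)(C)C(C)(C)C)C(=O)CC[C@]3(C)[C@H]2C)cc1
A6 | alternative 3 | methylenecyclohexane vinyl ketone precursor | COc1ccc(CO[C@@H]2CC[C@@H]([C@H](O[Si](C)(C)C(C)(C)C)C(=O)C=C)C(=C)[C@H]2C)cc1
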